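Everything rests on assembling luteolin ring B from open-chain carbons. In that ring C3′ and C4′ bear the two neighbouring hydroxyls, while the opposite edge, C1′–C6′, bears flavone C2 and flavanone C6: the substitution left behind when a butadiene oxygenated at both inner carbons adds across an internal alkyne. One [4+2] cycloaddition forms C1′–C2′ and C5′–C6′ and closes the carbocycle. The crowded aryl–aryl bond never has to be coupled, because it enters as an aryl–alkyne bond. The dienophile is a methyl arylpropiolate whose phloroglucinol ring carries benzyl ethers beside the alkyne, a MOM ether para to it (the future O1) and a bromine that reserves the site of the later acetyl group.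

Key step: step 7

Assumption 1: the stereocentre of the target reads as (2R). The biaryl axis carries no descriptor and is taken as free to rotate in the heptaphenol, so slowly interconverting rotamers of benzylated intermediates are carried on together.

Assumption 2: (S)-t-BuPyOx is assigned to the (2R) product by transferring the facial preference known for cyclic enones to the chromone. If a trial on a simple chromone shows the opposite sense, the equally available (R)-ligand is used.

Step 1
Reactants: 1 2,4,6-trihydroxybenzaldehyde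
Product: 2 2,6-dihydroxy-4-(methoxymethoxy)benzaldehyde
Conditions: MOMCl (1.0 equiv), K2CO3 (1.1 equiv), acetone, 0 °C to rt
Reagents that add atoms: chloromethyl methyl ether (MOMCl), COCCl
Why: Chemoselective Williamson-type O-alkylation, in which the 4-OH is the most acidic hydroxyl and the only one that cannot hydrogen-bond to the formyl oxygen, so one equivalent of MOMCl should take it first.

Step 2
Reactants: 2 2,6-dihydroxy-4-(methoxymethoxy)benzaldehyde
Product: 3 2,6-bis(benzyloxy)-4-(methoxymethoxy)benzaldehyde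
Conditions: BnBr (2.4 equiv), K2CO3 (3 equiv), DMF, 60 °C
Reagents that add atoms: benzyl bromide, BrCc1ccccc1
Why: Williamson etherification with excess benzyl bromide and gentle heating overcomes the chelation of the two remaining phenols, and the MOM acetal is inert to carbonate.

Step 3
Reactants: 3 2,6-bis(benzyloxy)-4-(methoxymethoxy)benzaldehyde
Product: 4 2,6-bis(benzyloxy)-3-bromo-4-(methoxymethoxy)benzaldehyde
Conditions: NBS (1.0 equiv), MeCN, 0 °C, dark
Reagents that add atoms: N-bromosuccinimide, O=C1CCC(=O)N1Br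
Why: Electrophilic aromatic bromination at one of the two equivalent positions C3/C5, each ortho or para to three oxygens and meta to the formyl group, with the aldehyde and the first bromine slowing a second substitution, so that the future C4a is marked early and no Lewis-acid acylation is needed on a polybenzylated late intermediate.

Step 4
Reactants: 4 2,6-bis(benzyloxy)-3-bromo-4-(methoxymethoxy)benzaldehyde
Product: 5 1,3-bis(benzyloxy)-4-bromo-2-ethynyl-5-(methoxymethoxy)benzene
Conditions: dimethyl (1-diazo-2-oxopropyl)phosphonate (1.5 equiv), K2CO3 (2.5 equiv), MeOH/THF, rt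
Reagents that add atoms: dimethyl (1-diazo-2-oxopropyl)phosphonate, COP(=O)(OC)C(=[N+]=[N-])C(C)=O
Why: Seyferth–Gilbert homologation in the Ohira–Bestmann variant converts the non-enolisable aldehyde into the terminal alkyne under carbonate in methanol, conditions that spare the aryl bromide where an alkyllithium-based homologation would not.

Step 5
Reactants: 5 1,3-bis(benzyloxy)-4-bromo-2-ethynyl-5-(methoxymethoxy)benzene
Product: 7 methyl 3-[2,6-bis(benzyloxy)-3-bromo-4-(methoxymethoxy)phenyl]prop-2-ynoate, via lithium acetylide 6 (not isolated)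
Conditions: LiN(i-Pr)2 (1.1 equiv), THF, −78 °C; ClCO2Me (1.6 equiv), −78 to 0 °C
Reagents that add atoms: methyl chloroformate, COC(=O)Cl
Why: Acid–base metalation of the terminal alkyne by an amide base, which cannot undergo bromine–lithium exchange and finds no hydrogen ortho to bromine for aryne formation, followed by C-acylation of the acetylide with the chloroformate.

Step 6
Reactants: 8 butane-2,3-dione
Product: 9 2,3-bis(trimethylsilyloxy)buta-1,3-diene
Conditions: Me3SiOTf (2.2 equiv), Et3N (2.6 equiv), Et2O, 0 °C to rt; distillation under reduced pressure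
Reagents that add atoms: trimethylsilyl trifluoromethanesulfonate, C[Si](C)(C)OS(=O)(=O)C(F)(F)F
Why: Double soft enolisation and O-silylation of the 1,2-diketone is the standard preparation of this known diene, which is distilled and used fresh.

Step 7
Reactants: 7 methyl 3-[2,6-bis(benzyloxy)-3-bromo-4-(methoxymethoxy)phenyl]prop-2-ynoate; 9 2,3-bis(trimethylsilyloxy)buta-1,3-diene
Product: 10 methyl 2-[2,6-bis(benzyloxy)-3-bromo-4-(methoxymethoxy)phenyl]-4,5-bis(trimethylsilyloxy)cyclohexa-1,4-diene-1-carboxylate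
Conditions: 9 (4 equiv, in two portions), BHT (5 mol %), o-xylene, 150 °C, sealed silylated tube, argon; excess diene removed in vacuo, crude product carried on
Reagents that add atoms: none
Why: Thermal, concerted π4s + π2s cycloaddition of normal electron demand, in which the HOMO of the doubly oxygen-donor diene 9 meets the LUMO of the ester-conjugated triple bond of 7 and both new σ bonds (diene CH2 termini to the two alkyne carbons, the future C1′–C2′ and C5′–C6′) form in one event. The closest known reaction type is the addition of 2,3-bis(silyloxy)butadienes to acetylenic esters and, more broadly, the Diels–Alder benzannulation of acceptor-bearing arylalkynes used to reach crowded biaryls. The single ring is closed intermolecularly in the [4+2] mode as a cyclohexa-1,4-diene, and no stereocentre is created. Regiochemistry does not arise because the diene is twofold symmetric, so what is needed is rate and chemoselectivity, that is cycloaddition ahead of diene oligomerisation, desilylation or Michael-type attack of the silyl enol ether. The substrate secures this through the ester acceptor, the inductive pull of bromine on an otherwise strongly donating ring, the rod-like alkyne that holds both benzyloxy groups away from the reacting carbons while the aryl plane turns perpendicular, and the unsubstituted diene termini, and Lewis acids are left out on purpose. A second addition is excluded because the remaining acrylate double bond of 10 is tetrasubstituted.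

Step 8
Reactants: 10 methyl 2-[2,6-bis(benzyloxy)-3-bromo-4-(methoxymethoxy)phenyl]-4,5-bis(trimethylsilyloxy)cyclohexa-1,4-diene-1-carboxylate
Product: 11 methyl 2-[2,6-bis(benzyloxy)-3-bromo-4-(methoxymethoxy)phenyl]-4,5-bis(trimethylsilyloxy)benzoate
Conditions: DDQ (1.0 equiv), anhydrous toluene, 0 °C to rt; filtration
Reagents that add atoms: none
Why: Dehydrogenative aromatisation, in which DDQ takes hydride from a doubly allylic CH2 and the arenium ion loses a proton, is fast at room temperature where benzyl ethers, MOM acetal and aryl bromide are inert, and any partial loss of silyl groups is harmless because the next step converges.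

Step 9
Reactants: 11 methyl 2-[2,6-bis(benzyloxy)-3-bromo-4-(methoxymethoxy)phenyl]-4,5-bis(trimethylsilyloxy)benzoate
Product: 12 methyl 4,5-bis(benzyloxy)-2-[2,6-bis(benzyloxy)-3-bromo-4-(methoxymethoxy)phenyl]benzoate
Conditions: CsF (3 equiv), BnBr (3 equiv), DMF, rt, argon
Reagents that add atoms: benzyl bromide, BrCc1ccccc1
Why: Fluoride-triggered desilylation with in situ Williamson benzylation traps each phenoxide as it forms, so the oxidation-prone free catechol is never handled.

Step 10
Reactants: 12 methyl 4,5-bis(benzyloxy)-2-[2,6-bis(benzyloxy)-3-bromo-4-(methoxymethoxy)phenyl]benzoate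
Product: 13 methyl 4,5-bis(benzyloxy)-2-[2,6-bis(benzyloxy)-3-(1-ethoxyethenyl)-4-(methoxymethoxy)phenyl]benzoate
Conditions: tributyl(1-ethoxyvinyl)stannane (1.5 equiv), Pd2(dba)3 (3 mol %), P(t-Bu)3 (7 mol %), CsF (2.2 equiv), 1,4-dioxane, 90 °C; chromatography on Et3N-washed silica
Reagents that add atoms: tributyl(1-ethoxyvinyl)stannane, CCCC[Sn](CCCC)(CCCC)C(=C)OCC
Why: Stille coupling with a bulky electron-rich phosphine on zerovalent palladium and fluoride activation of tin is the variant suited to hindered, electron-rich aryl bromides, and it places the acetyl group, masked as a base-stable enol ether, exactly at the carbon fixed by the bromine.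

Step 11
Reactants: 14 2′,4′,6′-trihydroxyacetophenone
Product: 15 1-[2,4-bis(benzyloxy)-6-hydroxyphenyl]ethan-1-one
Conditions: BnBr (2.05 equiv), K2CO3 (2.2 equiv), DMF, rt to 50 °C
Reagents that add atoms: benzyl bromide, BrCc1ccccc1
Why: Selective Williamson etherification stops at the dibenzyl ether because the last hydroxyl is strongly chelated to the acetyl carbonyl.

Step 12
Reactants: 13 methyl 4,5-bis(benzyloxy)-2-[2,6-bis(benzyloxy)-3-(1-ethoxyethenyl)-4-(methoxymethoxy)phenyl]benzoate; 15 1-[2,4-bis(benzyloxy)-6-hydroxyphenyl]ethan-1-one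
Product: 17 2-{2-[3-acetyl-2,6-bis(benzyloxy)-4-hydroxyphenyl]-4,5-bis(benzyloxy)phenyl}-5,7-bis(benzyloxy)-4H-chromen-4-one, via 1,3-diketone 16 (not isolated)
Conditions: 15 (1.5 equiv), LiN(SiMe3)2 (3.5 equiv), THF, −78 to −10 °C; add 13, −10 °C to rt; aq HCl quench, concentrate; conc. HCl, MeOH/THF, 55 °C
Reagents that add atoms: water, O
Why: Crossed Claisen condensation of the lithium dianion of 15 with the non-enolisable ester 13, a flavone entry proven on ortho-substituted benzoates, is followed by one mild Brønsted-acid operation that cyclodehydrates the diketone to the flavone, removes the MOM group and hydrolyses the enol ether to the acetyl group while all benzyl ethers, including the one next to the acetyl, stay in place.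

Step 13
Reactants: 17 2-{2-[3-acetyl-2,6-bis(benzyloxy)-4-hydroxyphenyl]-4,5-bis(benzyloxy)phenyl}-5,7-bis(benzyloxy)-4H-chromen-4-one
Product: 19 5,7-bis(benzyloxy)-6-{4,5-bis(benzyloxy)-2-[5,7-bis(benzyloxy)-4-oxo-4H-chromen-2-yl]phenyl}-4H-chromen-4-one, via enaminone 18 (not isolated)
Conditions: Me2NCH(OMe)2 (5 equiv), toluene, 95 °C; evaporate; conc. HCl, CH2Cl2, 40 °C
Reagents that add atoms: N,N-dimethylformamide dimethyl acetal, COC(OC)N(C)C
Why: The enaminone route to 2,3-unsubstituted chromones (condensation of the methyl ketone, then acid-induced addition–elimination) can close only through the single free phenol, the former MOM oxygen para to the biaryl bond, which fixes the C6 and not the C8 linkage.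

Step 14
Reactants: 19 5,7-bis(benzyloxy)-6-{4,5-bis(benzyloxy)-2-[5,7-bis(benzyloxy)-4-oxo-4H-chromen-2-yl]phenyl}-4H-chromen-4-one; 20 4-(benzyloxy)phenylboronic acid
Product: 21 (2R)-5,7-bis(benzyloxy)-2-[4-(benzyloxy)phenyl]-6-{4,5-bis(benzyloxy)-2-[5,7-bis(benzyloxy)-4-oxo-4H-chromen-2-yl]phenyl}-2,3-dihydro-4H-chromen-4-one
Conditions: 20 (2.5 equiv), Pd(OCOCF3)2 (10 mol %), (S)-t-BuPyOx (12 mol %), NH4PF6 (30 mol %), H2O (5 equiv), ClCH2CH2Cl, 60 °C
Reagents that add atoms: none
Why: Enantioselective conjugate addition of an arylboronic acid to a chromone under cationic divalent palladium with a pyridine–oxazoline ligand (transmetalation, face-selective insertion of C2=C3 into the aryl–palladium bond, protonolysis) sets C2, the tert-butyl group of the ligand shielding one face so that the aryl group should arrive to give (2R), while the flavone with its fully substituted C2 is no acceptor and the base-free medium gives no path to ring-opening racemisation.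

Step 15
Reactants: 21 (2R)-5,7-bis(benzyloxy)-2-[4-(benzyloxy)phenyl]-6-{4,5-bis(benzyloxy)-2-[5,7-bis(benzyloxy)-4-oxo-4H-chromen-2-yl]phenyl}-2,3-dihydro-4H-chromen-4-one
Product: 22 (2R)-6-[2-(5,7-dihydroxy-4-oxo-4H-chromen-2-yl)-4,5-dihydroxyphenyl]-5,7-dihydroxy-2-(4-hydroxyphenyl)-2,3-dihydro-4H-chromen-4-one
Conditions: H2 (1 atm), Pd/C (10 wt % Pd), THF/MeOH, rt; stopped when uptake ends
Reagents that add atoms: none
Why: Catalytic hydrogenolysis removes all seven benzyl ethers under neutral conditions, so the chalcone ring-opening that would racemise C2 or move the linkage from C6 to C8 cannot start, and primary benzyl ethers cleave well before the ring C2–O1 bond or the flavone double bond is touched.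

Compound list
1 | 2,4,6-trihydroxybenzaldehyde | O=Cc1c(O)cc(O)cc1O | starting material
2 | 2,6-dihydroxy-4-(methoxymethoxy)benzaldehyde | O=Cc1c(O)cc(OCOC)cc1O | intermediate
3 | 2,6-bis(benzyloxy)-4-(methoxymethoxy)benzaldehyde | O=Cc1c(OCc2ccccc2)cc(OCOC)cc1OCc1ccccc1 | intermediate
4 | 2,6-bis(benzyloxy)-3-bromo-4-(methoxymethoxy)benzaldehyde | O=Cc1c(OCc2ccccc2)c(Br)c(OCOC)cc1OCc1ccccc1 | intermediate
5 | 1,3-bis(benzyloxy)-4-bromo-2-ethynyl-5-(methoxymethoxy)benzene | C#Cc1c(OCc2ccccc2)c(Br)c(OCOC)cc1OCc1ccccc1 | intermediate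
6 | {[2,6-bis(benzyloxy)-3-bromo-4-(methoxymethoxy)phenyl]ethynyl}lithium | [Li]C#Cc1c(OCc2ccccc2)c(Br)c(OCOC)cc1OCc1ccccc1 | intermediate
7 | methyl 3-[2,6-bis(benzyloxy)-3-bromo-4-(methoxymethoxy)phenyl]prop-2-ynoate | COC(=O)C#Cc1c(OCc2ccccc2)c(Br)c(OCOC)cc1OCc1ccccc1 | intermediate
8 | butane-2,3-dione | CC(=O)C(C)=O | starting material
9 | 2,3-bis(trimethylsilyloxy)buta-1,3-diene | C=C(O[Si](C)(C)C)C(=C)O[Si](C)(C)C | intermediate
10 | methyl 2-[2,6-bis(benzyloxy)-3-bromo-4-(methoxymethoxy)phenyl]-4,5-bis(trimethylsilyloxy)cyclohexa-1,4-diene-1-carboxylate | COC(=O)C1=C(c2c(OCc3ccccc3)c(Br)c(OCOC)cc2OCc2ccccc2)CC(O[Si](C)(C)C)=C(O[Si](C)(C)C)C1 | intermediate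
11 | methyl 2-[2,6-bis(benzyloxy)-3-bromo-4-(methoxymethoxy)phenyl]-4,5-bis(trimethylsilyloxy)benzoate | COC(=O)c1cc(O[Si](C)(C)C)c(O[Si](C)(C)C)cc1-c1c(OCc2ccccc2)c(Br)c(OCOC)cc1OCc1ccccc1 | intermediate
12 | methyl 4,5-bis(benzyloxy)-2-[2,6-bis(benzyloxy)-3-bromo-4-(methoxymethoxy)phenyl]benzoate | COC(=O)c1cc(OCc2ccccc2)c(OCc2ccccc2)cc1-c1c(OCc2ccccc2)c(Br)c(OCOC)cc1OCc1ccccc1 | intermediate
13 | methyl 4,5-bis(benzyloxy)-2-[2,6-bis(benzyloxy)-3-(1-ethoxyethenyl)-4-(methoxymethoxy)phenyl]benzoate | COC(=O)c1cc(OCc2ccccc2)c(OCc2ccccc2)cc1-c1c(OCc2ccccc2)c(C(=C)OCC)c(OCOC)cc1OCc1ccccc1 | intermediate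
14 | 2′,4′,6′-trihydroxyacetophenone | CC(=O)c1c(O)cc(O)cc1O | starting material
15 | 1-[2,4-bis(benzyloxy)-6-hydroxyphenyl]ethan-1-one | CC(=O)c1c(O)cc(OCc2ccccc2)cc1OCc1ccccc1 | intermediate
16 | 1-[2,4-bis(benzyloxy)-6-hydroxyphenyl]-3-{4,5-bis(benzyloxy)-2-[2,6-bis(benzyloxy)-3-(1-ethoxyethenyl)-4-(methoxymethoxy)phenyl]phenyl}propane-1,3-dione | O=C(CC(=O)c1c(O)cc(OCc2ccccc2)cc1OCc1ccccc1)c1cc(OCc2ccccc2)c(OCc2ccccc2)cc1-c1c(OCc2ccccc2)c(C(=C)OCC)c(OCOC)cc1OCc1ccccc1 | intermediate
17 | 2-{2-[3-acetyl-2,6-bis(benzyloxy)-4-hydroxyphenyl]-4,5-bis(benzyloxy)phenyl}-5,7-bis(benzyloxy)-4H-chromen-4-one | CC(=O)c1c(O)cc(OCc2ccccc2)c(-c2cc(OCc3ccccc3)c(OCc3ccccc3)cc2-c2cc(=O)c3c(OCc4ccccc4)cc(OCc4ccccc4)cc3o2)c1OCc1ccccc1 | intermediate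
18 | 2-{4,5-bis(benzyloxy)-2-[2,6-bis(benzyloxy)-3-[(E)-3-(dimethylamino)prop-2-enoyl]-4-hydroxyphenyl]phenyl}-5,7-bis(benzyloxy)-4H-chromen-4-one | CN(C)/C=C/C(=O)c1c(O)cc(OCc2ccccc2)c(-c2cc(OCc3ccccc3)c(OCc3ccccc3)cc2-c2cc(=O)c3c(OCc4ccccc4)cc(OCc4ccccc4)cc3o2)c1OCc1ccccc1 | intermediate
19 | 5,7-bis(benzyloxy)-6-{4,5-bis(benzyloxy)-2-[5,7-bis(benzyloxy)-4-oxo-4H-chromen-2-yl]phenyl}-4H-chromen-4-one | O=c1ccoc2cc(OCc3ccccc3)c(-c3cc(OCc4ccccc4)c(OCc4ccccc4)cc3-c3cc(=O)c4c(OCc5ccccc5)cc(OCc5ccccc5)cc4o3)c(OCc3ccccc3)c12 | intermediate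
20 | 4-(benzyloxy)phenylboronic acid | OB(O)c1ccc(OCc2ccccc2)cc1 | starting material
21 | (2R)-5,7-bis(benzyloxy)-2-[4-(benzyloxy)phenyl]-6-{4,5-bis(benzyloxy)-2-[5,7-bis(benzyloxy)-4-oxo-4H-chromen-2-yl]phenyl}-2,3-dihydro-4H-chromen-4-one | O=C1C[C@H](c2ccc(OCc3ccccc3)cc2)Oc2cc(OCc3ccccc3)c(-c3cc(OCc4ccccc4)c(OCc4ccccc4)cc3-c3cc(=O)c4c(OCc5ccccc5)cc(OCc5ccccc5)cc4o3)c(OCc3ccccc3)c21 | intermediate
22 | (2R)-6-[2-(5,7-dihydroxy-4-oxo-4H-chromen-2-yl)-4,5-dihydroxyphenyl]-5,7-dihydroxy-2-(4-hydroxyphenyl)-2,3-dihydro-4H-chromen-4-one | O=C1C[C@H](c2ccc(O)cc2)Oc2cc(O)c(-c3cc(O)c(O)cc3-c3cc(=O)c4c(O)cc(O)cc4o3)c(O)c21 | target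

Total step count: 15. Longest linear sequence: 13 steps (steps 1–5, 7–10 and 12–15, from 2,4,6-trihydroxybenzaldehyde).

Steps most likely to fail

**Step 7.**
- **Risk:** The cycloaddition may be too slow. The triple bond is flanked by two ortho substituents and fed by a donor ring, so the diene may oligomerise or lose its silyl groups before it adds.
- **Fallback:** The biaryl bond is made by cross-coupling instead of ring construction, setting out from aldehyde 3.
  - Pinnick oxidation (NaClO2, NaH2PO4, 2-methylbut-2-ene, t-BuOH/H2O) should give 2,6-bis(benzyloxy)-4-(methoxymethoxy)benzoic acid F1.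
  - Commercial methyl 3,4-bis(benzyloxy)benzoate is iodinated para to its 3-benzyloxy group (NIS, CF3CO2H, MeCN) to methyl 4,5-bis(benzyloxy)-2-iodobenzoate F2.
  - Palladium-catalysed decarboxylative biaryl coupling of the two (PdCl2, AsPh3, Ag2CO3, DMSO, 150 °C) is a reaction type established for 2,6-dialkoxybenzoic acids. It should give methyl 4,5-bis(benzyloxy)-2-[2,6-bis(benzyloxy)-4-(methoxymethoxy)phenyl]benzoate F3.
  - NBS in MeCN at 0 °C then brominates the far more activated phloroglucinol ring, and the route is rejoined at 12.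

**Step 14.**
- **Risk:** Insertion into the electron-rich, heavily substituted chromone may lag behind protodeboronation of the boronic acid, or facial selectivity may erode.
- **Fallback:** The pyranone ring is closed by oxa-Michael addition and the enantiomers are separated, setting out from hydroxyacetophenone 17.
  - Claisen–Schmidt condensation with commercial 4-(benzyloxy)benzaldehyde (KOH, EtOH/THF, rt) should give the (E)-2′-hydroxychalcone F4.
  - NaOAc in refluxing EtOH cyclises it through the only free phenol to the racemic flavanone F5.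
  - Preparative HPLC on an amylose tris(3,5-dimethylphenylcarbamate) phase delivers 21, where the route is rejoined.
  - The (2S)-flavanone F6 is returned to the racemate with NaOAc in hot EtOH and recycled.

**Step 12.**
- **Risk:** Attack of the enolate on the ester carbonyl, which is shielded by the twisted ortho aryl group, may be sluggish, so that proton transfer and self-condensation of the ketone take over.
- **Fallback:** The acyl transfer is made intramolecular, setting out from ester 13.
  - Saponification (LiOH, THF/MeOH/H2O, 60 °C; acidified only to pH 5 with NaH2PO4 to spare the enol ether) should give the biaryl carboxylic acid F7.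
  - The acid is esterified at once with phenol 15 (EDC·HCl, DMAP, CH2Cl2) to the 2-acetyl-3,5-bis(benzyloxy)phenyl ester F8.
  - Baker–Venkataraman rearrangement (KOt-Bu, THF, rt) should then give diketone 16, where the route is rejoined, and 16 is cyclised with HCl in MeOH/THF as in step 12.

Further compounds
F1 | step 7 | 2,6-bis(benzyloxy)-4-(methoxymethoxy)benzoic acid | OC(=O)c1c(OCc2ccccc2)cc(OCOC)cc1OCc1ccccc1
F2 | step 7 | methyl 4,5-bis(benzyloxy)-2-iodobenzoate | COC(=O)c1cc(OCc2ccccc2)c(OCc2ccccc2)cc1I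
F3 | step 7 | methyl 4,5-bis(benzyloxy)-2-[2,6-bis(benzyloxy)-4-(methoxymethoxy)phenyl]benzoate | COC(=O)c1cc(OCc2ccccc2)c(OCc2ccccc2)cc1-c1c(OCc2ccccc2)cc(OCOC)cc1OCc1ccccc1
F4 | step 14 | 2-{4,5-bis(benzyloxy)-2-[2,6-bis(benzyloxy)-3-{(E)-3-[4-(benzyloxy)phenyl]prop-2-enoyl}-4-hydroxyphenyl]phenyl}-5,7-bis(benzyloxy)-4H-chromen-4-one | O=C(/C=C/c1ccc(OCc2ccccc2)cc1)c1c(O)cc(OCc2ccccc2)c(-c2cc(OCc3ccccc3)c(OCc3ccccc3)cc2-c2cc(=O)c3c(OCc4ccccc4)cc(OCc4ccccc4)cc3o2)c1OCc1ccccc1
F5 | step 14 | racemic 5,7-bis(benzyloxy)-2-[4-(benzyloxy)phenyl]-6-{4,5-bis(benzyloxy)-2-[5,7-bis(benzyloxy)-4-oxo-4H-chromen-2-yl]phenyl}-2,3-dihydro-4H-chromen-4-one | O=C1CC(c2ccc(OCc3ccccc3)cc2)Oc2cc(OCc3ccccc3)c(-c3cc(OCc4ccccc4)c(OCc4ccccc4)cc3-c3cc(=O)c4c(OCc5ccccc5)cc(OCc5ccccc5)cc4o3)c(OCc3ccccc3)c21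
F6 | step 14 | (2S)-5,7-bis(benzyloxy)-2-[4-(benzyloxy)phenyl]-6-{4,5-bis(benzyloxy)-2-[5,7-bis(benzyloxy)-4-oxo-4H-chromen-2-yl]phenyl}-2,3-dihydro-4H-chromen-4-one | O=C1C[C@@H](c2ccc(OCc3ccccc3)cc2)Oc2cc(OCc3ccccc3)c(-c3cc(OCc4ccccc4)c(OCc4ccccc4)cc3-c3cc(=O)c4c(OCc5ccccc5)cc(OCc5ccccc5)cc4o3)c(OCc3ccccc3)c21
F7 | step 12 | 4,5-bis(benzyloxy)-2-[2,6-bis(benzyloxy)-3-(1-ethoxyethenyl)-4-(methoxymethoxy)phenyl]benzoic acid | OC(=O)c1cc(OCc2ccccc2)c(OCc2ccccc2)cc1-c1c(OCc2ccccc2)c(C(=C)OCC)c(OCOC)cc1OCc1ccccc1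
F8 | step 12 | 2-acetyl-3,5-bis(benzyloxy)phenyl 4,5-bis(benzyloxy)-2-[2,6-bis(benzyloxy)-3-(1-ethoxyethenyl)-4-(methoxymethoxy)phenyl]benzoate | CC(=O)c1c(OC(=O)c2cc(OCc3ccccc3)c(OCc3ccccc3)cc2-c2c(OCc3ccccc3)c(C(=C)OCC)c(OCOC)cc2OCc2ccccc2)cc(OCc2ccccc2)cc1OCc1ccccc1
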